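**Retrosynthetic overview**
1. Target 9 ⇐ 8 by removing only the C15 acetate; 8 ⇐ 5 by C7–O formation (allylic C–H hydroxylation on the α-face).
2. 5 ⇐ 4 by loss of acetic acid across C8–C17; 4 ⇐ 3 by a 1,3-shift of the acetate oxygen from C13 to C15.
3. 3 ⇐ 2 by acetylation; 2 ⇐ sclareol 1 by the key step, C19–O formation on the axial 4β-methyl (new enzymatic C–H hydroxylation that creates the C4 stereocentre).
4. No ring and no C–C bond is made: rings A and B, C5, C9, C10 and all twenty skeletal carbons come with sclareol; every bond formed or moved is C–O.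

Assumption: the SMILES is read as the normal-series labdane (13E)-7α,15-dihydroxylabda-8(17),13-dien-19-yl acetate (5α-H, 9α-H, 10β-CH3, 4β-CH2OAc, axial 7α-OH).

**Route**

Step 1
Reactants: 1 (−)-sclareol, (13R)-labd-14-ene-8α,13-diol
Product: 2 19-hydroxysclareol, (13R)-labd-14-ene-8α,13,19-triol
Conditions: engineered cytochrome P450 BM3 (CYP102A1) C19-hydroxylase variant in clarified E. coli lysate, air, NADP+ (cat.), D-glucose, glucose dehydrogenase, KH2PO4/K2HPO4 buffer pH 8, hydroxypropyl-β-cyclodextrin, 25 °C
Reagents that add atoms: dioxygen, O=O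
Why: Proposed new method: site-selective hydroxylation of the axial 4β-methyl (C19) of sclareol by a laboratory-evolved P450 BM3 variant; the iron-oxo (ferryl) porphyrin radical cation abstracts a hydrogen atom from whichever C–H is held nearest the iron and the carbon radical rebounds onto the iron-bound hydroxyl, so the site is set by the binding pose and not by bond strength; BM3 variants that hydroxylate sclareol and sclareolide at C3β already dock ring A over the heme, and C19 is gauche to that 3β-hydrogen (about 2.5 Å away), so reshaping the pocket roof (saturation mutagenesis at residues 78, 82, 87, 263 and 328, GC–MS screen for the C19 alcohol) should move the oxidised site by one carbon while the equatorial 4α-methyl (C18) points away from the iron; oxidising only the 4β-methyl makes C4 a stereocentre with CH2OH β (axial, cis to C20); closest known reactions are the P450 BM3 variant C3β-hydroxylation of sclareol, the evolved-BM3 methyl hydroxylation of artemisinin and the wild-type fungal ring A hydroxylation of sclareol.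

Step 2
Reactants: 2 19-hydroxysclareol
Product: 3 (13R)-labd-14-ene-8α,13,19-triyl triacetate
Conditions: AcCl, PhNMe2, CH2Cl2, 0 °C to rt
Reagents that add atoms: acetyl chloride, CC(Cl)=O
Why: Exhaustive O-acetylation (esterification) under the AcCl/N,N-dimethylaniline conditions that are standard for the two hindered tertiary hydroxyls of sclareol; the primary C19 alcohol reacts first and no stereocentre is touched.

Step 3
Reactants: 3 (13R)-labd-14-ene-8α,13,19-triyl triacetate
Product: 4 (13E)-labd-13-ene-8α,15,19-triyl triacetate
Conditions: PdCl2(MeCN)2 (5 mol %), THF, rt; E isomer isolated on AgNO3-impregnated silica, Z isomer resubmitted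
Reagents that add atoms: none
Why: Divalent-palladium-catalysed [3,3] transposition of the tertiary allylic acetate (Overman-type cyclisation-induced rearrangement) moves the oxygen from C13 to C15 and forms the trisubstituted 13-ene under thermodynamic control, E predominating (expected about 3:1); the Z isomer is separable and re-equilibrates with the same catalyst.

Step 4
Reactants: 4 (13E)-labd-13-ene-8α,15,19-triyl triacetate
Product: 5 (13E)-labda-8(17),13-diene-15,19-diyl diacetate (agathadiol diacetate)
Conditions: NaHCO3, DMSO, 150 °C
Reagents that add atoms: none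
Why: Buffered thermal dehydroacetoxylation (syn/ion-pair elimination of a tertiary acetate): the equatorial 8α-acetate leaves with relief of the C17/C20 1,3-diaxial strain and can reach a syn-periplanar hydrogen only on the axial C17 methyl, so the exocyclic 8(17)-alkene is the kinetic product, while NaHCO3 traps the acetic acid that would isomerise the alkene into the ring.

Step 5
Reactants: 5 (13E)-labda-8(17),13-diene-15,19-diyl diacetate
Product: 8 (13E)-7α-hydroxylabda-8(17),13-diene-15,19-diyl diacetate, via allylseleninic acid 6 (not isolated), via selenoxylate ester 7 (not isolated)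
Conditions: SeO2 (30 mol %), t-BuOOH (3 equiv), CH2Cl2, rt
Reagents that add atoms: selenium dioxide, O=[Se]=O; tert-butyl hydroperoxide, CC(C)(C)OO
Why: Riley–Sharpless allylic oxidation: the ene reaction at the 1,1-disubstituted alkene removes the axial 7α-hydrogen, and the suprafacial [2,3]-sigmatropic shift returns the alkene to C8=C17 and delivers oxygen to the α-face of C7 (axial 7α-OH, the usual outcome for labd-8(17)-enes); the 13-ene is deactivated by its allylic acetate, as in geranyl acetate.

Step 6
Reactants: 8 (13E)-7α-hydroxylabda-8(17),13-diene-15,19-diyl diacetate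
Product: 9 (13E)-7α,15-dihydroxylabda-8(17),13-dien-19-yl acetate (target)
Conditions: K2CO3 (0.3 equiv), MeOH, 0 °C, stopped at mono-deacetylation
Reagents that add atoms: none
Why: Kinetically selective base-catalysed transesterification (Zemplén-type methanolysis): the unhindered primary allylic C15 acetate is cleaved well before the neopentyl, axial C19 acetate next to the quaternary C4.

**Compound list**
1 | (−)-sclareol, (13R)-labd-14-ene-8α,13-diol | C[C@@]1(O)CC[C@H]2C(C)(C)CCC[C@]2(C)[C@H]1CC[C@@](C)(O)C=C | starting material
2 | 19-hydroxysclareol, (13R)-labd-14-ene-8α,13,19-triol (4β-CH2OH) | C[C@@]1(O)CC[C@H]2[C@@](C)(CO)CCC[C@]2(C)[C@H]1CC[C@@](C)(O)C=C | intermediate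
3 | (13R)-labd-14-ene-8α,13,19-triyl triacetate | C[C@@]1(OC(C)=O)CC[C@H]2[C@@](C)(COC(C)=O)CCC[C@]2(C)[C@H]1CC[C@@](C)(OC(C)=O)C=C | intermediate
4 | (13E)-labd-13-ene-8α,15,19-triyl triacetate | C[C@@]1(OC(C)=O)CC[C@H]2[C@@](C)(COC(C)=O)CCC[C@]2(C)[C@H]1CC/C(C)=C/COC(C)=O | intermediate
5 | (13E)-labda-8(17),13-diene-15,19-diyl diacetate | C=C1CC[C@H]2[C@@](C)(COC(C)=O)CCC[C@]2(C)[C@H]1CC/C(C)=C/COC(C)=O | intermediate
6 | (13E)-15,19-diacetoxylabda-7,13-diene-17-seleninic acid (ene adduct, Se on C17) | O[Se](=O)CC1=CC[C@H]2[C@@](C)(COC(C)=O)CCC[C@]2(C)[C@H]1CC/C(C)=C/COC(C)=O | intermediate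
7 | (13E)-15,19-diacetoxylabda-8(17),13-dien-7α-yl hydrogen selenoxylate (RO–Se–OH ester of divalent selenium) | C=C1[C@H](O[Se]O)C[C@H]2[C@@](C)(COC(C)=O)CCC[C@]2(C)[C@H]1CC/C(C)=C/COC(C)=O | intermediate
8 | (13E)-7α-hydroxylabda-8(17),13-diene-15,19-diyl diacetate | C=C1[C@H](O)C[C@H]2[C@@](C)(COC(C)=O)CCC[C@]2(C)[C@H]1CC/C(C)=C/COC(C)=O | intermediate
9 | (13E)-7α,15-dihydroxylabda-8(17),13-dien-19-yl acetate (CNP0209062.1) | C=C1[C@H](O)C[C@H]2[C@@](C)(COC(C)=O)CCC[C@]2(C)[C@H]1CC/C(C)=C/CO | target

**Totals and risk**
Total steps: 6. Longest linear sequence: 6 (from sclareol).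

The three steps most likely to fail:

Step 1 (the proposed enzymatic C19 hydroxylation): no variant may reach useful selectivity for the axial methyl over C2, C3 and C18. Fallback with known chemistry, setting out from 1 and coming back at 2: ferment sclareol with a wild-type Cunninghamella strain, a long-established preparative biotransformation that hydroxylates ring A (2α, C18 and, as a lesser product, C19), and isolate 2 from its isomers by chromatography. The approach changes from one designed, site-specific catalyst to an unselective whole-organism oxidation followed by isomer separation; it makes no new compound, F0.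

Step 4 (thermal loss of the tertiary acetate): the endocyclic 7-ene and 8-ene isomers may take over, or the primary acetates may be partly lost at 150 °C. Fallback, setting out from 4 and coming back at 5: replace the thermal elimination by an E2 dehydration of the free tertiary alcohol. LiAlH4 (THF, 0 °C) removes all three acetates to give (13E)-labd-13-ene-8α,15,19-triol F1. Ac2O/pyridine at 0 °C re-acetylates only the two primary hydroxyls to give (13E)-8α-hydroxylabd-13-ene-15,19-diyl diacetate F2. SOCl2/pyridine in CH2Cl2 at −78 °C then dehydrates the equatorial 8α-alcohol, whose only anti-periplanar hydrogens sit on the C17 methyl, to give 5.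

Step 5 (SeO2 oxidation with two alkenes present): SeO2 may also attack the allylic positions of the 13-ene or over-oxidise to the 7-ketone. Fallback, setting out from 2 and coming back at 8: change the order so that the allylic oxidation is run while the side chain still carries the inert vinyl group. Ac2O/Et3N/DMAP (CH2Cl2, rt) acetylates the primary C19 and the side-chain C13 hydroxyls but should spare the more hindered ring 8α-hydroxyl, giving (13R)-8α-hydroxylabd-14-ene-13,19-diyl diacetate F3. SOCl2/pyridine at −78 °C dehydrates it to (13R)-labda-8(17),14-diene-13,19-diyl diacetate F4. SeO2/t-BuOOH now meets only one oxidisable alkene and gives (13R)-7α-hydroxylabda-8(17),14-diene-13,19-diyl diacetate F5. PdCl2(MeCN)2 in THF finally shifts the tertiary allylic acetate to C15 and gives 8, the E isomer being separated as in step 3.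

**Further compounds**
F0 | step 1 | none | none
F1 | step 4 | (13E)-labd-13-ene-8α,15,19-triol | C[C@@]1(O)CC[C@H]2[C@@](C)(CO)CCC[C@]2(C)[C@H]1CC/C(C)=C/CO
F2 | step 4 | (13E)-8α-hydroxylabd-13-ene-15,19-diyl diacetate | C[C@@]1(O)CC[C@H]2[C@@](C)(COC(C)=O)CCC[C@]2(C)[C@H]1CC/C(C)=C/COC(C)=O
F3 | step 5 | (13R)-8α-hydroxylabd-14-ene-13,19-diyl diacetate | C[C@@]1(O)CC[C@H]2[C@@](C)(COC(C)=O)CCC[C@]2(C)[C@H]1CC[C@@](C)(OC(C)=O)C=C
F4 | step 5 | (13R)-labda-8(17),14-diene-13,19-diyl diacetate | C=C1CC[C@H]2[C@@](C)(COC(C)=O)CCC[C@]2(C)[C@H]1CC[C@@](C)(OC(C)=O)C=C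
F5 | step 5 | (13R)-7α-hydroxylabda-8(17),14-diene-13,19-diyl diacetate | C=C1[C@H](O)C[C@H]2[C@@](C)(COC(C)=O)CCC[C@]2(C)[C@H]1CC[C@@](C)(OC(C)=O)C=C
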